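## Analysis of the target

The target 33 is a trans-fused decalin (decalin locants as in its name: C1 carries the arylmethyl group, C2 the exocyclic methylene, C4a and C8a are the fusion carbons, C5 is the quaternary carbon with the side chain, C6 is CHBr). It carries a 3,5-dibromo-2-hydroxybenzyl group on C1 and a (3R)-3-bromo-4-chloro-4-methylpentyl chain on C5. Five of the six stereocentres sit on the decalin: H-4a is trans to the C8a methyl, the C5 and C8a methyls are both axial on the same face, the C6 bromine is equatorial next to quaternary C5, and the C1 arylmethyl group is equatorial and cis to the C8a methyl. The sixth, the side-chain CHBr, is three bonds from the ring and cannot be set by substrate control. The sensitive groups are the tertiary chloride beside a secondary bromide (elimination, solvolysis), the neopentyl ring bromide, the exocyclic alkene (acid-induced migration), two aryl bromides (metalation, reduction) and a free, acidic phenol. The difficulty is three contiguous fully substituted or hindered ring carbons (C5, C4a, C8a) flanked by C6–Br and by C1, where enolate or displacement chemistry is poor. The strategy rests on the C2(=CH2)–C1(H)(CH2Ar) unit of ring A next to quaternary C8a. That is the pattern left when a 2-iodoalk-1-ene radical adds to the near carbon of a styrene and the benzylic radical is reduced.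

## Retrosynthetic reasoning

33 ← 32. The phenol is unmasked last. Its aryl silyl ether is the only group in 32 that fluoride attacks quickly, so the base-sensitive bromochloride is exposed to one mild step only.

32 ← 31 ← 30 ← 29. The side-chain C–Cl and C–Br bonds are cut back to the trisubstituted alkene of 29 through the epoxide 30. The remote stereocentre needs reagent control, and an epoxide of defined configuration can pass its chirality to the CHBr carbon by one inversion (30 to 31). The tertiary chloride then follows by substitution through a bridged bromonium ion, which leaves that carbon untouched (31 to 32).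

29 ← 28. The ring C–Br bond is cut to the axial alcohol 28, to be replaced with inversion. The bromide is placed after the radical step because a secondary alkyl bromide is itself a substrate for silyl radicals. This is the one weak joint in the endgame, and the risk section returns to it.

28 ← 27 ← 26. The C1–C2 bond of ring A is cut. Going forward, the vinyl radical from the 2-iodoalkene arm of 26 closes ring A onto the styrene, which creates the exocyclic methylene, the ring and the C1 stereocentre at once. Cutting here, and not at a ring-B bond, leaves a monocyclic precursor whose three ring stereocentres can be set by enolate and conjugate-addition chemistry.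

26 ← 25 ← 21 + 24 (24 from 23, 23 from 22). The styrene is cut at the aryl–benzylic carbon bond. An aryl Grignard reagent made by iodine–magnesium exchange adds to aldehyde 21, and dehydration can only give the conjugated E-alkene, since the sole β-hydrogens are on the CH2 next to the quaternary carbon. The aryl bromides come in intact from a commercial phenol.

21 ← 20 ← 18 ← 17 ← 16. The vinyl iodide is traced to a terminal alkyne by Markovnikov iodoboration and protonolysis, and the aldehyde to a methyl ester. The iodide is installed before the arene arrives, so the Lewis acidic boron reagent never meets the aryl silyl ether or the styrene.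

16 ← 15 ← 14. The axial carbinol comes from the ketone by hindered-hydride reduction, and the saturated ketone from an enone. The enone is needed earlier, because it blocks one flank of the ketone and forces enolisation toward C5.

14 ← 11 + 13, and 11 ← 9 + 10. The quaternary C5 is cut at both of its exocyclic C–C bonds: methyl first, then the 4-methylpent-3-enyl chain. The second electrophile enters anti to the neighbouring butynyl chain, and the target needs the chain trans and the methyl cis to it.

9 ← 8 ← 7 ← 6. The enone carbonyl is put in by allylic oxidation of cyclohexene 8, whose only allylic CH2 is the one required. Alkene 8 comes from ketone 6 through its enol triflate. A route through a 4-substituted 3-methylcyclohexenol and a Claisen rearrangement would reach the same cyclohexene, but as a racemate unless a resolution is added.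

6 ← 1 + 2 + 3 (via 4 and 5). Both ring bonds to the butynyl-bearing carbon and to the angular carbon are made in one flask by catalytic asymmetric conjugate addition and enolate alkylation. This fixes the absolute configuration at the start and the trans relation of the two arms that later become ring A.

## Alternatives that were turned down

Alternative 1: Ring B is cut at the C6–C7 and C5–C4a bonds. A chiral oxazaborolidinium-catalysed Diels–Alder reaction between the bromo enal A2 and the dienyne A3 would give the bromocyclohexene aldehyde A1. In its favour, one catalytic step sets three ring-B stereocentres, and the C–Br bond arrives with its final configuration, so no substitution at the neopentyl carbon is needed. On that point it is stronger than the chosen route. Against it, A2 is a trisubstituted, deactivated dienophile, and the 3-methyl and 4-alkyl groups of A3 direct regiochemistry in opposite senses. The secondary bromide of A1 would also have to survive every later step, which rules out radical, strongly basic and low-valent metal chemistry. A1 still lacks the angular quaternary carbon and ring A, and these would have to be built by adding carbon to its hindered trisubstituted alkene. The chosen strategy pays for its harder bromination with a single late step that makes ring A, the methylene and C1, and with a free choice of reagents before the bromide exists.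

Alternative 2: Ring B is cut at the C5–C6 bond. SmI2 (divalent samarium) would reduce an aldehyde to a ketyl that adds 6-exo to a β,β-disubstituted enoate, giving the decalin hydroxy ester A4. In its favour, the quaternary C5 and the C6 carbinol form together under chelation control, and the acetate arm is a ready handle for the side chain. For C5 this is at least as secure as a double alkylation. Against it, ketyl addition to a fully substituted β-carbon is slow relative to simple reduction or pinacol coupling. The carbinol of A4 also has the configuration of the final bromide, so inversion would give the wrong epimer unless it is oxidised and re-reduced. Most important, ring A of A4 carries only a masked ketone at C1. The arylmethyl group, its stereocentre and the C2 methylene would all have to be installed beside the angular carbon by olefination and enolate chemistry at a neopentyl ketone, and that is exactly what the chosen key step does in one operation. The step count after A4 would be higher.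

Alternative 3: The two aryl C–C bonds are cut. A siloxyalkyne on the C1 methylene arm would add across C3 and C6 of the dibromopyrone A6 on heating and lose CO2 to give the aryl silyl ether A5. In its favour, the dibromophenol is created last, so no aryl bromide is present during radical or organometallic steps, and the step is convergent. On chemoselectivity it is as strong as or stronger than the chosen route. Against it, it is only an endgame. The decalin, its C1 stereocentre and the exocyclic methylene must first be made by other means, so the real problem stays open. The siloxyalkyne has to be grown on a hindered arm in several steps, and the hot pyrone can also engage the two alkenes already present. The chosen route brings the arene in from a commercial phenol and uses its styrene to build ring A and C1.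

Key step: step 17

## Route

Remark: the enantiomer of the copper ligand in step 1 and of the fructose-derived ketone in step 20 is the one that gives the configurations drawn; the descriptors of the products state what is required.
Remark: for decalins 27–33 the locants of the target name are kept (C1 arylmethyl carbon, C2 methylidene carbon, C4a/C8a fusion carbons, C5 quaternary carbon, C6 carbinol or bromide carbon).

Step 1
Reactants: 1 2-methylcyclohex-2-en-1-one; 2 (4-bromobut-1-yn-1-yl)trimethylsilane; 3 methyl bromoacetate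
Product: 6 methyl 2-[(1S,6S)-1-methyl-2-oxo-6-[4-(trimethylsilyl)but-3-yn-1-yl]cyclohexyl]acetate, via Grignard reagent 4 (not isolated), via magnesium enolate 5 (not isolated)
Conditions: 2, Mg, Et2O; then 1, Cu(OTf)2 (cat.), chiral N-mesityl-N'-(2-hydroxyalkyl)imidazolinium salt (cat.), Et2O, −30 °C; then 3, DMPU, −30 → 23 °C
Reagents that add atoms: none
Why: Copper-catalysed asymmetric conjugate addition of a Grignard reagent to a 2-substituted cyclohexenone with in situ alkylation of the magnesium enolate; the chiral carbene–copper complex selects the enone face and fixes the butynyl-bearing carbon, and the bromoacetate approaches the enolate anti to that vicinal substituent, so the quaternary carbon has its methyl cis and its acetate arm trans to the butynyl chain.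

Step 2
Reactants: 6 methyl 2-[(1S,6S)-1-methyl-2-oxo-6-[4-(trimethylsilyl)but-3-yn-1-yl]cyclohexyl]acetate
Product: 7 methyl 2-[(1S,6S)-1-methyl-2-(trifluoromethanesulfonyloxy)-6-[4-(trimethylsilyl)but-3-yn-1-yl]cyclohex-2-en-1-yl]acetate
Conditions: KN(SiMe3)2, THF, −78 °C; PhNTf2, −78 → 0 °C
Reagents that add atoms: N-phenylbis(trifluoromethanesulfonimide), O=S(=O)(N(c1ccccc1)S(=O)(=O)C(F)(F)F)C(F)(F)F
Why: Enol triflate formation; the ketone can enolise only toward its CH2 flank because the other α-carbon is quaternary, and the silazide base is too weak to deprotonate the hindered ester.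

Step 3
Reactants: 7 methyl 2-[(1S,6S)-1-methyl-2-(trifluoromethanesulfonyloxy)-6-[4-(trimethylsilyl)but-3-yn-1-yl]cyclohex-2-en-1-yl]acetate
Product: 8 methyl 2-[(1S,6S)-1-methyl-6-[4-(trimethylsilyl)but-3-yn-1-yl]cyclohex-2-en-1-yl]acetate
Conditions: Pd(OAc)2 (cat.), PPh3, HCO2H, Bu3N, DMF, 60 °C
Reagents that add atoms: none
Why: Palladium-catalysed formate reduction of an enol triflate (oxidative addition, formate-to-hydride exchange, reductive elimination); intramolecular carbopalladation of the silylalkyne would need a bridgehead alkene and should not compete.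

Step 4
Reactants: 8 methyl 2-[(1S,6S)-1-methyl-6-[4-(trimethylsilyl)but-3-yn-1-yl]cyclohex-2-en-1-yl]acetate
Product: 9 methyl 2-[(1S,6R)-1-methyl-4-oxo-6-[4-(trimethylsilyl)but-3-yn-1-yl]cyclohex-2-en-1-yl]acetate
Conditions: Rh2(cap)4 (cap = caprolactamate, cat.), t-BuOOH (70% aq.), K2CO3, CH2Cl2, 23 °C
Reagents that add atoms: tert-butyl hydroperoxide, CC(C)(C)OO
Why: Radical allylic oxidation to the enone; the quaternary carbon leaves a single allylic CH2, and the peroxyl radical should be captured at that less hindered end of the allyl radical, giving the 4,4-disubstituted cyclohexenone.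

Step 5
Reactants: 9 methyl 2-[(1S,6R)-1-methyl-4-oxo-6-[4-(trimethylsilyl)but-3-yn-1-yl]cyclohex-2-en-1-yl]acetate; 10 iodomethane
Product: 11 methyl 2-[(1R,6R)-1,5-dimethyl-4-oxo-6-[4-(trimethylsilyl)but-3-yn-1-yl]cyclohex-2-en-1-yl]acetate (C5 epimers)
Conditions: LiN(SiMe3)2, THF, −78 °C; MeI, −78 → −40 °C
Reagents that add atoms: none
Why: α'-Alkylation of an enone; there is no γ-hydrogen, so only the cross-conjugated enolate forms, and the configuration of the new CH(CH3) carbon does not matter because it is enolised again in step 7.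

Step 6
Reactants: 12 5-bromo-2-methylpent-2-ene
Product: 13 5-iodo-2-methylpent-2-ene
Conditions: NaI, acetone, reflux
Reagents that add atoms: sodium iodide, [Na+].[I-]
Why: Finkelstein exchange on a primary bromide, driven by precipitation of NaBr; the iodide is the better partner for the hindered enolate of step 7.

Step 7
Reactants: 11 methyl 2-[(1R,6R)-1,5-dimethyl-4-oxo-6-[4-(trimethylsilyl)but-3-yn-1-yl]cyclohex-2-en-1-yl]acetate (C5 epimers); 13 5-iodo-2-methylpent-2-ene
Product: 14 methyl 2-[(1R,5R,6S)-1,5-dimethyl-5-(4-methylpent-3-en-1-yl)-4-oxo-6-[4-(trimethylsilyl)but-3-yn-1-yl]cyclohex-2-en-1-yl]acetate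
Conditions: LiN(SiMe3)2, THF, −78 → −30 °C; HMPA; 13, −30 → 0 °C
Reagents that add atoms: none
Why: Alkylation of the fully substituted lithium dienolate to a quaternary carbon; the vicinal butynyl chain turns pseudo-axial to avoid A(1,2) strain with the enolate methyl and shields its own face, so the iodide enters anti to it, which places the new chain trans and the methyl cis to the butynyl arm.

Step 8
Reactants: 14 methyl 2-[(1R,5R,6S)-1,5-dimethyl-5-(4-methylpent-3-en-1-yl)-4-oxo-6-[4-(trimethylsilyl)but-3-yn-1-yl]cyclohex-2-en-1-yl]acetate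
Product: 15 methyl 2-[(1S,2S,3R)-1,3-dimethyl-3-(4-methylpent-3-en-1-yl)-4-oxo-2-[4-(trimethylsilyl)but-3-yn-1-yl]cyclohexyl]acetate
Conditions: [(Ph3P)CuH]6, H2O (3 equiv), toluene, 23 °C
Reagents that add atoms: none
Why: Copper hydride conjugate reduction; hydride goes to the unsubstituted β-carbon of the enone, and the isolated trisubstituted alkene, the silylalkyne and the ester are not reduced.

Step 9
Reactants: 15 methyl 2-[(1S,2S,3R)-1,3-dimethyl-3-(4-methylpent-3-en-1-yl)-4-oxo-2-[4-(trimethylsilyl)but-3-yn-1-yl]cyclohexyl]acetate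
Product: 16 methyl 2-[(1S,2S,3R,4S)-4-hydroxy-1,3-dimethyl-3-(4-methylpent-3-en-1-yl)-2-[4-(trimethylsilyl)but-3-yn-1-yl]cyclohexyl]acetate
Conditions: LiBH(s-Bu)3, THF, −78 °C; then H2O
Reagents that add atoms: none
Why: Hindered-hydride reduction of a cyclohexanone; in the favoured chair (both future ring-A arms equatorial, the two methyls axial) the bulky borohydride attacks along the equatorial direction and gives the axial alcohol, cis to the 4-methylpentenyl chain, as is usual for 2,2-disubstituted cyclohexanones, and the ester is not reduced at −78 °C.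

Step 10
Reactants: 16 methyl 2-[(1S,2S,3R,4S)-4-hydroxy-1,3-dimethyl-3-(4-methylpent-3-en-1-yl)-2-[4-(trimethylsilyl)but-3-yn-1-yl]cyclohexyl]acetate
Product: 17 methyl 2-[(1S,2S,3R,4S)-2-(but-3-yn-1-yl)-4-hydroxy-1,3-dimethyl-3-(4-methylpent-3-en-1-yl)cyclohexyl]acetate
Conditions: K2CO3 (cat.), MeOH, 23 °C
Reagents that add atoms: none
Why: Base-catalysed methanolysis of the C(sp)–Si bond; the methyl ester is unchanged by methoxide exchange and is too hindered to hydrolyse.

Step 11
Reactants: 17 methyl 2-[(1S,2S,3R,4S)-2-(but-3-yn-1-yl)-4-hydroxy-1,3-dimethyl-3-(4-methylpent-3-en-1-yl)cyclohexyl]acetate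
Product: 18 methyl 2-[(1S,2S,3R,4S)-2-(but-3-yn-1-yl)-1,3-dimethyl-3-(4-methylpent-3-en-1-yl)-4-(triethylsilyloxy)cyclohexyl]acetate
Conditions: Et3SiOTf, 2,6-lutidine, CH2Cl2, −78 → 0 °C
Reagents that add atoms: triethylsilyl trifluoromethanesulfonate, CC[Si](CC)(CC)OS(=O)(=O)C(F)(F)F
Why: Silylation of a hindered secondary alcohol with a silyl triflate; the triethylsilyl ether is chosen because it can later be removed by mild acid without touching an aryl silyl ether.

Step 12
Reactants: 18 methyl 2-[(1S,2S,3R,4S)-2-(but-3-yn-1-yl)-1,3-dimethyl-3-(4-methylpent-3-en-1-yl)-4-(triethylsilyloxy)cyclohexyl]acetate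
Product: 20 methyl 2-[(1S,2S,3R,4S)-2-(3-iodobut-3-en-1-yl)-1,3-dimethyl-3-(4-methylpent-3-en-1-yl)-4-(triethylsilyloxy)cyclohexyl]acetate, via alkenylborane 19 (not isolated)
Conditions: 9-iodo-9-borabicyclo[3.3.1]nonane, pentane, −20 → 0 °C; then AcOH, 0 °C
Reagents that add atoms: 9-iodo-9-borabicyclo[3.3.1]nonane, IB1C2CCCC1CCC2
Why: Haloboration of a terminal alkyne followed by protodeboronation; the B–I bond adds syn with boron on the terminal and iodine on the internal carbon, acetic acid replaces boron by hydrogen, and alkenes do not undergo haloboration.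

Step 13
Reactants: 20 methyl 2-[(1S,2S,3R,4S)-2-(3-iodobut-3-en-1-yl)-1,3-dimethyl-3-(4-methylpent-3-en-1-yl)-4-(triethylsilyloxy)cyclohexyl]acetate
Product: 21 2-[(1S,2S,3R,4S)-2-(3-iodobut-3-en-1-yl)-1,3-dimethyl-3-(4-methylpent-3-en-1-yl)-4-(triethylsilyloxy)cyclohexyl]acetaldehyde
Conditions: i-Bu2AlH (1.1 equiv), CH2Cl2, −78 °C; aq. Rochelle salt
Reagents that add atoms: none
Why: Partial reduction of an ester to the aldehyde; the tetrahedral aluminium hemiacetal of this neopentyl-type ester is stable at −78 °C and collapses only on work-up, and the vinyl iodide is inert.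

Step 14
Reactants: 22 2,4-dibromo-6-iodophenol
Product: 23 (2,4-dibromo-6-iodophenoxy)tri(propan-2-yl)silane
Conditions: i-Pr3SiOTf, Et3N, CH2Cl2, 0 → 23 °C
Reagents that add atoms: triisopropylsilyl trifluoromethanesulfonate, CC(C)[Si](C(C)C)(C(C)C)OS(=O)(=O)C(F)(F)F
Why: Silylation of an acidic, doubly ortho-substituted phenol; the bulky triisopropylsilyl group is chosen to resist silyl migration in step 15 and the buffered base of step 20.

Step 15
Reactants: 23 (2,4-dibromo-6-iodophenoxy)tri(propan-2-yl)silane; 21 2-[(1S,2S,3R,4S)-2-(3-iodobut-3-en-1-yl)-1,3-dimethyl-3-(4-methylpent-3-en-1-yl)-4-(triethylsilyloxy)cyclohexyl]acetaldehyde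
Product: 25 1-{3,5-dibromo-2-[tri(propan-2-yl)silyloxy]phenyl}-2-[(1S,2S,3R,4S)-2-(3-iodobut-3-en-1-yl)-1,3-dimethyl-3-(4-methylpent-3-en-1-yl)-4-(triethylsilyloxy)cyclohexyl]ethan-1-ol (carbinol epimers), via arylmagnesium chloride 24 (not isolated)
Conditions: 23, i-PrMgCl·LiCl (0.98 equiv), THF, −40 °C; then 21, −40 → −10 °C; AcOH quench at −40 °C
Reagents that add atoms: none
Why: Iodine–magnesium exchange followed by Grignard addition to an aldehyde; exchange is much faster at C–I than at C–Br, the arylmagnesium has no ortho halogen and cannot form an aryne, and the cold acidic quench prevents transfer of the silyl group from the phenol oxygen to the new alkoxide; the carbinol centre is removed in step 16.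

Step 16
Reactants: 25 1-{3,5-dibromo-2-[tri(propan-2-yl)silyloxy]phenyl}-2-[(1S,2S,3R,4S)-2-(3-iodobut-3-en-1-yl)-1,3-dimethyl-3-(4-methylpent-3-en-1-yl)-4-(triethylsilyloxy)cyclohexyl]ethan-1-ol (carbinol epimers)
Product: 26 triethyl{[(1S,2R,3S,4S)-4-[(E)-2-{3,5-dibromo-2-[tri(propan-2-yl)silyloxy]phenyl}ethenyl]-3-(3-iodobut-3-en-1-yl)-2,4-dimethyl-2-(4-methylpent-3-en-1-yl)cyclohexyl]oxy}silane
Conditions: Burgess reagent (methyl N-(triethylammoniosulfonyl)carbamate), toluene, 60 °C
Reagents that add atoms: none
Why: Burgess dehydration by syn elimination of the sulfamate; the only β-hydrogens lie on the CH2 next to the quaternary carbon, so only the styrene can form, and the transition state with the aryl group anti to the bulky ring gives the E-alkene from both carbinol epimers.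

Step 17
Reactants: 26 triethyl{[(1S,2R,3S,4S)-4-[(E)-2-{3,5-dibromo-2-[tri(propan-2-yl)silyloxy]phenyl}ethenyl]-3-(3-iodobut-3-en-1-yl)-2,4-dimethyl-2-(4-methylpent-3-en-1-yl)cyclohexyl]oxy}silane
Product: 27 {2,4-dibromo-6-[((1R,4aS,5R,6S,8aS)-5,8a-dimethyl-2-methylidene-5-(4-methylpent-3-en-1-yl)-6-(triethylsilyloxy)decahydronaphthalen-1-yl)methyl]phenoxy}tri(propan-2-yl)silane
Conditions: (Me3Si)3SiH (1.3 equiv), Et3B (0.3 equiv, in portions), trace air, toluene (0.02 M), 0 → 23 °C
Reagents that add atoms: none
Why: Ethyl radicals from Et3B and oxygen generate the silyl radical, which abstracts iodine from the vinyl iodide far faster than bromine from the two aryl C–Br bonds, giving a σ-vinyl radical at the future C2. This radical adds to the styrene carbon bonded to the angular quaternary carbon, forming the C2–C1 bond and ring A in the 6-exo-trig mode; 7-endo attack is disfavoured because only exo attack yields a benzylic radical. The benzylic radical takes hydrogen from the silane to give the ArCH2 group and a new silyl radical that carries the chain. The closest known reaction type is the tin- or silicon-hydride-mediated 6-exo cyclisation of 2-iodoalk-1-enes onto styrenes. The new stereocentre C1 is controlled by the ring-B chair, in which the iodobutenyl arm and the styryl group are both equatorial and trans, so ring A can only close as the second chair of a trans-decalin. Within that chair the exocyclic styrene carbon should sit pseudo-equatorial, avoiding syn-axial contact with H-4a and the C3 hydrogen, which puts the arylmethyl group equatorial and cis to the C8a methyl. The step needs chemoselectivity (C–I over C–Br, secured by the rate gap), cyclisation ahead of direct reduction (secured by dilution and by the activated styrene acceptor), and facial selectivity at C1 (secured by the chair just described).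

Step 18
Reactants: 27 {2,4-dibromo-6-[((1R,4aS,5R,6S,8aS)-5,8a-dimethyl-2-methylidene-5-(4-methylpent-3-en-1-yl)-6-(triethylsilyloxy)decahydronaphthalen-1-yl)methyl]phenoxy}tri(propan-2-yl)silane
Product: 28 {2,4-dibromo-6-[((1R,4aS,5R,6S,8aS)-6-hydroxy-5,8a-dimethyl-2-methylidene-5-(4-methylpent-3-en-1-yl)decahydronaphthalen-1-yl)methyl]phenoxy}tri(propan-2-yl)silane
Conditions: PPTS, MeOH–CH2Cl2 (1:1), 23 → 40 °C
Reagents that add atoms: none
Why: Acid-catalysed methanolysis of the alkyl triethylsilyl ether; aryl silyl ethers are cleaved by base or fluoride but are slow under mild acid, and pyridinium tosylate is too weak to isomerise the exocyclic alkene.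

Step 19
Reactants: 28 {2,4-dibromo-6-[((1R,4aS,5R,6S,8aS)-6-hydroxy-5,8a-dimethyl-2-methylidene-5-(4-methylpent-3-en-1-yl)decahydronaphthalen-1-yl)methyl]phenoxy}tri(propan-2-yl)silane
Product: 29 {2,4-dibromo-6-[((1R,4aS,5R,6R,8aS)-6-bromo-5,8a-dimethyl-2-methylidene-5-(4-methylpent-3-en-1-yl)decahydronaphthalen-1-yl)methyl]phenoxy}tri(propan-2-yl)silane
Conditions: CBr4, P(n-C8H17)3, toluene, 70 °C
Reagents that add atoms: tetrabromomethane, BrC(Br)(Br)Br
Why: Appel bromination; bromide displaces the axial alkoxyphosphonium group from the opposite face, so the bromine ends equatorial with inversion (6S to 6R), and the small, strongly nucleophilic trialkylphosphine is the variant that works on neopentyl-type secondary cyclohexanols.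

Step 20
Reactants: 29 {2,4-dibromo-6-[((1R,4aS,5R,6R,8aS)-6-bromo-5,8a-dimethyl-2-methylidene-5-(4-methylpent-3-en-1-yl)decahydronaphthalen-1-yl)methyl]phenoxy}tri(propan-2-yl)silane
Product: 30 {2,4-dibromo-6-[((1R,4aS,5R,6R,8aS)-6-bromo-5-{2-[(2S)-3,3-dimethyloxiran-2-yl]ethyl}-5,8a-dimethyl-2-methylidenedecahydronaphthalen-1-yl)methyl]phenoxy}tri(propan-2-yl)silane
Conditions: L-fructose-derived Shi ketone (0.3 equiv), KHSO5 (Oxone), K2CO3, Bu4NHSO4, MeCN–CH2(OMe)2–aq. Na2B4O7 buffer (pH 10.5), 0 °C
Reagents that add atoms: potassium peroxymonosulfate, [K+].[O-]S(=O)(=O)OO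
Why: Shi epoxidation by a chiral dioxirane; the trisubstituted side-chain alkene is more electron-rich and less hindered than the exocyclic methylene and should react first, and the ketone enantiomer sets the (S)-epoxide by reagent control, so any minor enantiomer carried from step 1 becomes a separable diastereomer.

Step 21
Reactants: 30 {2,4-dibromo-6-[((1R,4aS,5R,6R,8aS)-6-bromo-5-{2-[(2S)-3,3-dimethyloxiran-2-yl]ethyl}-5,8a-dimethyl-2-methylidenedecahydronaphthalen-1-yl)methyl]phenoxy}tri(propan-2-yl)silane
Product: 31 {2,4-dibromo-6-[((1R,4aS,5R,6R,8aS)-6-bromo-5-[(3R)-3-bromo-4-hydroxy-4-methylpentyl]-5,8a-dimethyl-2-methylidenedecahydronaphthalen-1-yl)methyl]phenoxy}tri(propan-2-yl)silane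
Conditions: Li2NiBr4 (divalent nickel), THF, 0 → 23 °C; then H2O
Reagents that add atoms: dilithium tetrabromonickelate, [Li+].[Li+].Br[Ni-2](Br)(Br)Br
Why: Nucleophilic epoxide opening by a soft, weakly acidic bromide source; attack at the secondary epoxide carbon from the back gives the secondary bromide with inversion (S to R) and the tertiary alcohol.

Step 22
Reactants: 31 {2,4-dibromo-6-[((1R,4aS,5R,6R,8aS)-6-bromo-5-[(3R)-3-bromo-4-hydroxy-4-methylpentyl]-5,8a-dimethyl-2-methylidenedecahydronaphthalen-1-yl)methyl]phenoxy}tri(propan-2-yl)silane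
Product: 32 {2,4-dibromo-6-[((1R,4aS,5R,6R,8aS)-6-bromo-5-[(3R)-3-bromo-4-chloro-4-methylpentyl]-5,8a-dimethyl-2-methylidenedecahydronaphthalen-1-yl)methyl]phenoxy}tri(propan-2-yl)silane
Conditions: SOCl2, 2,6-di-tert-butylpyridine, CH2Cl2, −40 → 0 °C
Reagents that add atoms: thionyl chloride, O=S(Cl)Cl
Why: Substitution of a β-bromo alcohol with neighbouring-group participation; the tertiary chlorosulfite ionises with help from the adjacent bromine to a bromonium ion, chloride opens it at the tertiary carbon, and the C–Br stereocentre is never broken, while the hindered base traps HCl before it can add to the exocyclic alkene.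

Step 23
Reactants: 32 {2,4-dibromo-6-[((1R,4aS,5R,6R,8aS)-6-bromo-5-[(3R)-3-bromo-4-chloro-4-methylpentyl]-5,8a-dimethyl-2-methylidenedecahydronaphthalen-1-yl)methyl]phenoxy}tri(propan-2-yl)silane
Product: 33 2,4-dibromo-6-{[(1R,4aS,5R,6R,8aS)-6-bromo-5-[(3R)-3-bromo-4-chloro-4-methylpentyl]-5,8a-dimethyl-2-methylidenedecahydronaphthalen-1-yl]methyl}phenol
Conditions: Bu4NF, AcOH (1:1.2), THF, 0 °C
Reagents that add atoms: none
Why: Fluoride cleavage of an aryl silyl ether; the electron-poor phenoxide is a good leaving group on silicon, and the acetic acid buffer keeps fluoride from acting as a base toward the tertiary chloride and the secondary bromides.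

## Compound list

1 | 2-methylcyclohex-2-en-1-one | CC1=CCCCC1=O | starting material
2 | (4-bromobut-1-yn-1-yl)trimethylsilane | C[Si](C)(C)C#CCCBr | starting material
3 | methyl bromoacetate | COC(=O)CBr | starting material
4 | [4-(trimethylsilyl)but-3-yn-1-yl]magnesium bromide | C[Si](C)(C)C#CCC[Mg]Br | intermediate (not isolated)
5 | bromomagnesium enolate of (3S)-2-methyl-3-[4-(trimethylsilyl)but-3-yn-1-yl]cyclohexanone | C[Si](C)(C)C#CCC[C@@H]1CCCC(O[Mg]Br)=C1C | intermediate (not isolated)
6 | methyl 2-[(1S,6S)-1-methyl-2-oxo-6-[4-(trimethylsilyl)but-3-yn-1-yl]cyclohexyl]acetate | C[Si](C)(C)C#CCC[C@@H]1CCCC(=O)[C@@]1(C)CC(=O)OC | intermediate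
7 | methyl 2-[(1S,6S)-1-methyl-2-(trifluoromethanesulfonyloxy)-6-[4-(trimethylsilyl)but-3-yn-1-yl]cyclohex-2-en-1-yl]acetate | C[Si](C)(C)C#CCC[C@@H]1CCC=C(OS(=O)(=O)C(F)(F)F)[C@@]1(C)CC(=O)OC | intermediate
8 | methyl 2-[(1S,6S)-1-methyl-6-[4-(trimethylsilyl)but-3-yn-1-yl]cyclohex-2-en-1-yl]acetate | C[Si](C)(C)C#CCC[C@@H]1CCC=C[C@@]1(C)CC(=O)OC | intermediate
9 | methyl 2-[(1S,6R)-1-methyl-4-oxo-6-[4-(trimethylsilyl)but-3-yn-1-yl]cyclohex-2-en-1-yl]acetate | C[Si](C)(C)C#CCC[C@@H]1CC(=O)C=C[C@@]1(C)CC(=O)OC | intermediate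
10 | iodomethane | CI | starting material
11 | methyl 2-[(1R,6R)-1,5-dimethyl-4-oxo-6-[4-(trimethylsilyl)but-3-yn-1-yl]cyclohex-2-en-1-yl]acetate (C5 epimers) | C[Si](C)(C)C#CCC[C@@H]1C(C)C(=O)C=C[C@@]1(C)CC(=O)OC | intermediate
12 | 5-bromo-2-methylpent-2-ene | CC(C)=CCCBr | starting material
13 | 5-iodo-2-methylpent-2-ene | CC(C)=CCCI | intermediate
14 | methyl 2-[(1R,5R,6S)-1,5-dimethyl-5-(4-methylpent-3-en-1-yl)-4-oxo-6-[4-(trimethylsilyl)but-3-yn-1-yl]cyclohex-2-en-1-yl]acetate | C[Si](C)(C)C#CCC[C@@H]1[C@@](C)(CCC=C(C)C)C(=O)C=C[C@@]1(C)CC(=O)OC | intermediate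
15 | methyl 2-[(1S,2S,3R)-1,3-dimethyl-3-(4-methylpent-3-en-1-yl)-4-oxo-2-[4-(trimethylsilyl)but-3-yn-1-yl]cyclohexyl]acetate | C[Si](C)(C)C#CCC[C@@H]1[C@@](C)(CCC=C(C)C)C(=O)CC[C@@]1(C)CC(=O)OC | intermediate
16 | methyl 2-[(1S,2S,3R,4S)-4-hydroxy-1,3-dimethyl-3-(4-methylpent-3-en-1-yl)-2-[4-(trimethylsilyl)but-3-yn-1-yl]cyclohexyl]acetate | C[Si](C)(C)C#CCC[C@@H]1[C@@](C)(CCC=C(C)C)[C@@H](O)CC[C@@]1(C)CC(=O)OC | intermediate
17 | methyl 2-[(1S,2S,3R,4S)-2-(but-3-yn-1-yl)-4-hydroxy-1,3-dimethyl-3-(4-methylpent-3-en-1-yl)cyclohexyl]acetate | C#CCC[C@@H]1[C@@](C)(CCC=C(C)C)[C@@H](O)CC[C@@]1(C)CC(=O)OC | intermediate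
18 | methyl 2-[(1S,2S,3R,4S)-2-(but-3-yn-1-yl)-1,3-dimethyl-3-(4-methylpent-3-en-1-yl)-4-(triethylsilyloxy)cyclohexyl]acetate | C#CCC[C@@H]1[C@@](C)(CCC=C(C)C)[C@@H](O[Si](CC)(CC)CC)CC[C@@]1(C)CC(=O)OC | intermediate
19 | 9-[(Z)-2-iodoalk-1-enyl]-9-borabicyclo[3.3.1]nonane adduct of 18 (boron on the terminal carbon, iodine on the internal carbon, cis) | I/C(CC[C@@H]1[C@@](C)(CCC=C(C)C)[C@@H](O[Si](CC)(CC)CC)CC[C@@]1(C)CC(=O)OC)=C\B1C2CCCC1CCC2 | intermediate (not isolated)
20 | methyl 2-[(1S,2S,3R,4S)-2-(3-iodobut-3-en-1-yl)-1,3-dimethyl-3-(4-methylpent-3-en-1-yl)-4-(triethylsilyloxy)cyclohexyl]acetate | C=C(I)CC[C@@H]1[C@@](C)(CCC=C(C)C)[C@@H](O[Si](CC)(CC)CC)CC[C@@]1(C)CC(=O)OC | intermediate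
21 | 2-[(1S,2S,3R,4S)-2-(3-iodobut-3-en-1-yl)-1,3-dimethyl-3-(4-methylpent-3-en-1-yl)-4-(triethylsilyloxy)cyclohexyl]acetaldehyde | C=C(I)CC[C@@H]1[C@@](C)(CCC=C(C)C)[C@@H](O[Si](CC)(CC)CC)CC[C@@]1(C)CC=O | intermediate
22 | 2,4-dibromo-6-iodophenol | Oc1c(Br)cc(Br)cc1I | starting material
23 | (2,4-dibromo-6-iodophenoxy)tri(propan-2-yl)silane | CC(C)[Si](C(C)C)(C(C)C)Oc1c(Br)cc(Br)cc1I | intermediate
24 | {3,5-dibromo-2-[tri(propan-2-yl)silyloxy]phenyl}magnesium chloride | CC(C)[Si](C(C)C)(C(C)C)Oc1c(Br)cc(Br)cc1[Mg]Cl | intermediate (not isolated)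
25 | 1-{3,5-dibromo-2-[tri(propan-2-yl)silyloxy]phenyl}-2-[(1S,2S,3R,4S)-2-(3-iodobut-3-en-1-yl)-1,3-dimethyl-3-(4-methylpent-3-en-1-yl)-4-(triethylsilyloxy)cyclohexyl]ethan-1-ol (carbinol epimers) | C=C(I)CC[C@@H]1[C@@](C)(CCC=C(C)C)[C@@H](O[Si](CC)(CC)CC)CC[C@@]1(C)CC(O)c1cc(Br)cc(Br)c1O[Si](C(C)C)(C(C)C)C(C)C | intermediate
26 | triethyl{[(1S,2R,3S,4S)-4-[(E)-2-{3,5-dibromo-2-[tri(propan-2-yl)silyloxy]phenyl}ethenyl]-3-(3-iodobut-3-en-1-yl)-2,4-dimethyl-2-(4-methylpent-3-en-1-yl)cyclohexyl]oxy}silane | C=C(I)CC[C@@H]1[C@@](C)(CCC=C(C)C)[C@@H](O[Si](CC)(CC)CC)CC[C@@]1(C)/C=C/c1cc(Br)cc(Br)c1O[Si](C(C)C)(C(C)C)C(C)C | intermediate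
27 | {2,4-dibromo-6-[((1R,4aS,5R,6S,8aS)-5,8a-dimethyl-2-methylidene-5-(4-methylpent-3-en-1-yl)-6-(triethylsilyloxy)decahydronaphthalen-1-yl)methyl]phenoxy}tri(propan-2-yl)silane | C=C1CC[C@@H]2[C@@](C)(CCC=C(C)C)[C@@H](O[Si](CC)(CC)CC)CC[C@@]2(C)[C@@H]1Cc1cc(Br)cc(Br)c1O[Si](C(C)C)(C(C)C)C(C)C | intermediate
28 | {2,4-dibromo-6-[((1R,4aS,5R,6S,8aS)-6-hydroxy-5,8a-dimethyl-2-methylidene-5-(4-methylpent-3-en-1-yl)decahydronaphthalen-1-yl)methyl]phenoxy}tri(propan-2-yl)silane | C=C1CC[C@@H]2[C@@](C)(CCC=C(C)C)[C@@H](O)CC[C@@]2(C)[C@@H]1Cc1cc(Br)cc(Br)c1O[Si](C(C)C)(C(C)C)C(C)C | intermediate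
29 | {2,4-dibromo-6-[((1R,4aS,5R,6R,8aS)-6-bromo-5,8a-dimethyl-2-methylidene-5-(4-methylpent-3-en-1-yl)decahydronaphthalen-1-yl)methyl]phenoxy}tri(propan-2-yl)silane | C=C1CC[C@@H]2[C@@](C)(CCC=C(C)C)[C@H](Br)CC[C@@]2(C)[C@@H]1Cc1cc(Br)cc(Br)c1O[Si](C(C)C)(C(C)C)C(C)C | intermediate
30 | {2,4-dibromo-6-[((1R,4aS,5R,6R,8aS)-6-bromo-5-{2-[(2S)-3,3-dimethyloxiran-2-yl]ethyl}-5,8a-dimethyl-2-methylidenedecahydronaphthalen-1-yl)methyl]phenoxy}tri(propan-2-yl)silane | C=C1CC[C@@H]2[C@@](C)(CC[C@@H]3OC3(C)C)[C@H](Br)CC[C@@]2(C)[C@@H]1Cc1cc(Br)cc(Br)c1O[Si](C(C)C)(C(C)C)C(C)C | intermediate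
31 | {2,4-dibromo-6-[((1R,4aS,5R,6R,8aS)-6-bromo-5-[(3R)-3-bromo-4-hydroxy-4-methylpentyl]-5,8a-dimethyl-2-methylidenedecahydronaphthalen-1-yl)methyl]phenoxy}tri(propan-2-yl)silane | C=C1CC[C@@H]2[C@@](C)(CC[C@@H](Br)C(C)(C)O)[C@H](Br)CC[C@@]2(C)[C@@H]1Cc1cc(Br)cc(Br)c1O[Si](C(C)C)(C(C)C)C(C)C | intermediate
32 | {2,4-dibromo-6-[((1R,4aS,5R,6R,8aS)-6-bromo-5-[(3R)-3-bromo-4-chloro-4-methylpentyl]-5,8a-dimethyl-2-methylidenedecahydronaphthalen-1-yl)methyl]phenoxy}tri(propan-2-yl)silane | C=C1CC[C@@H]2[C@@](C)(CC[C@@H](Br)C(C)(C)Cl)[C@H](Br)CC[C@@]2(C)[C@@H]1Cc1cc(Br)cc(Br)c1O[Si](C(C)C)(C(C)C)C(C)C | intermediate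
33 | 2,4-dibromo-6-{[(1R,4aS,5R,6R,8aS)-6-bromo-5-[(3R)-3-bromo-4-chloro-4-methylpentyl]-5,8a-dimethyl-2-methylidenedecahydronaphthalen-1-yl]methyl}phenol | C=C1CC[C@@H]2[C@@](C)(CC[C@@H](Br)C(C)(C)Cl)[C@H](Br)CC[C@@]2(C)[C@@H]1Cc1cc(Br)cc(Br)c1O | target

## Step count and risk

Total: 23 steps. Longest linear sequence: 21 steps (steps 1–5, 7–13 and 15–23); steps 6 and 14 prepare the two side reagents.

Least certain steps:

**Step 17 (key step).** Three things may go wrong:
- Closure may also go through the transition state with the styrene terminus pseudo-axial, which lowers facial selectivity at C1.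
- Hydrogen transfer from the silane to the stabilised benzylic radical is slow, so the chain may break down or the radical may be captured by oxygen.
- The vinyl radical may be reduced before it cyclises, or may abstract the hydrogen on the silyloxy-bearing carbon (1,6-translocation).

Fallback, from 18 back to 27: the radical chain is replaced by a palladium-hydride reductive enyne cyclisation. Ester 18 is reduced with i-Bu2AlH at −78 °C to 2-[(1S,2S,3R,4S)-2-(but-3-yn-1-yl)-1,3-dimethyl-3-(4-methylpent-3-en-1-yl)-4-(triethylsilyloxy)cyclohexyl]acetaldehyde F1. Addition of 24 as in step 15 gives the carbinol epimers of 1-{3,5-dibromo-2-[tri(propan-2-yl)silyloxy]phenyl}-2-[(1S,2S,3R,4S)-2-(but-3-yn-1-yl)-1,3-dimethyl-3-(4-methylpent-3-en-1-yl)-4-(triethylsilyloxy)cyclohexyl]ethan-1-ol F2. Burgess dehydration gives the enyne triethyl{[(1S,2R,3S,4S)-3-(but-3-yn-1-yl)-4-[(E)-2-{3,5-dibromo-2-[tri(propan-2-yl)silyloxy]phenyl}ethenyl]-2,4-dimethyl-2-(4-methylpent-3-en-1-yl)cyclohexyl]oxy}silane F3. With Pd2(dba)3·CHCl3 (zerovalent palladium), P(o-tol)3, AcOH and Et3SiH in benzene at 23 °C, F3 should undergo hydropalladation of the alkyne, syn carbopalladation of the styrene through the same trans-decalin chair, and hydride capture of the alkylpalladium by the silane, giving 27. Oxidative addition into the hindered aryl bromides should be slow at this temperature.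

**Step 4.** Oxygen may be delivered to both ends of the allyl radical, giving the transposed enone as well, and the propargylic CH2 may be oxidised.

Fallback, from 6 back to 9, by 1,3-carbonyl transposition: dehydrogenation of 6 with IBX in DMSO–toluene at 70 °C gives methyl 2-[(1S,6R)-1-methyl-2-oxo-6-[4-(trimethylsilyl)but-3-yn-1-yl]cyclohex-3-en-1-yl]acetate F4. Nucleophilic epoxidation (H2O2, NaOH, MeOH, 0 °C) gives the 3,4-epoxide of F4, F5. Wharton transposition (N2H4·H2O, AcOH, MeOH, 23 °C) gives methyl 2-[(1S,6R)-4-hydroxy-1-methyl-6-[4-(trimethylsilyl)but-3-yn-1-yl]cyclohex-2-en-1-yl]acetate F6 as a carbinol mixture, and Dess–Martin oxidation gives 9.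

**Step 7.** C-alkylation of the hindered, fully substituted enolate by an unactivated primary iodide may be slow. Proton transfer, O-alkylation or attack of the enolate on the ester may then take over on warming.

Fallback, from 11 back to 14: the chain is built from an allyl group. The enolate of 11 (LiN(SiMe3)2, THF, −78 °C) is alkylated with allyl bromide, again anti to the butynyl chain, to give methyl 2-[(1R,5R,6S)-1,5-dimethyl-4-oxo-5-(prop-2-en-1-yl)-6-[4-(trimethylsilyl)but-3-yn-1-yl]cyclohex-2-en-1-yl]acetate F7. Hydroboration of the terminal alkene with disiamylborane at 0 °C and NaBO3 oxidation gives methyl 2-[(1R,5R,6S)-5-(3-hydroxypropyl)-1,5-dimethyl-4-oxo-6-[4-(trimethylsilyl)but-3-yn-1-yl]cyclohex-2-en-1-yl]acetate F8. Dess–Martin oxidation gives methyl 2-[(1R,5R,6S)-1,5-dimethyl-4-oxo-5-(3-oxopropyl)-6-[4-(trimethylsilyl)but-3-yn-1-yl]cyclohex-2-en-1-yl]acetate F9. Wittig reaction with the ylide from isopropyltriphenylphosphonium iodide and KN(SiMe3)2 is selective for the aldehyde and gives 14.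

**Step 9.** If the monocyclic ketone reacts through its other chair, hydride is delivered to the wrong face and the equatorial alcohol forms.

Fallback, from 15 back to 28: the stereocentre is set after ring closure. Ketone 15 is reduced with NaBH4 without regard to selectivity and the epimers are carried together through steps 10–18. This gives 28 mixed with its C6 epimer, {2,4-dibromo-6-[((1R,4aS,5R,6R,8aS)-6-hydroxy-5,8a-dimethyl-2-methylidene-5-(4-methylpent-3-en-1-yl)decahydronaphthalen-1-yl)methyl]phenoxy}tri(propan-2-yl)silane F11. Dess–Martin oxidation of the mixture gives the single decalone {2,4-dibromo-6-[((1R,4aS,5R,8aS)-5,8a-dimethyl-2-methylidene-5-(4-methylpent-3-en-1-yl)-6-oxodecahydronaphthalen-1-yl)methyl]phenoxy}tri(propan-2-yl)silane F10. LiBH(s-Bu)3 at −78 °C reduces F10 from the equatorial direction of the rigid trans-decalin, as is usual for such 2,2-disubstituted decalones, and returns 28.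

**Step 19.** The axial methyl on C5 lies anti to the leaving group and blocks the backside path. Ionisation with 1,2-methyl shift, or anti elimination toward C7, may therefore outrun substitution.

Fallback, from 28 back to 29: the oxyphosphonium intermediate is replaced by an isolable sulfonate. Chloromethanesulfonyl chloride and pyridine in CH2Cl2 at 0 °C give the axial chloromethanesulfonate of 28, F12. F12 is displaced by Bu4NBr in toluene at 60–80 °C under neutral, non-ionising conditions, a method that has succeeded at hindered secondary carbons, giving 29 with inversion.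

**Step 21.** Bromide may attack the tertiary epoxide carbon instead of the secondary one.

Fallback, from 30 back to 32: the bromine is delivered to the secondary carbon intramolecularly. Opening of 30 under acidic conditions (aq. HBr, Et2O, 0 °C) places bromide on the tertiary carbon and gives {2,4-dibromo-6-[((1R,4aS,5R,6R,8aS)-6-bromo-5-[(3S)-4-bromo-3-hydroxy-4-methylpentyl]-5,8a-dimethyl-2-methylidenedecahydronaphthalen-1-yl)methyl]phenoxy}tri(propan-2-yl)silane F13, with the carbinol configuration retained. With SOCl2 and 2,6-di-tert-butylpyridine, the secondary chlorosulfite of F13 is displaced from the back by the neighbouring bromine. This gives the same bromonium ion as in step 22, and chloride opens it at the tertiary carbon, so 32 results with the same (3R) configuration. A mixture of 31 and F13 from step 21 would therefore converge on 32.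

## Further compounds

F1 | step 17 | 2-[(1S,2S,3R,4S)-2-(but-3-yn-1-yl)-1,3-dimethyl-3-(4-methylpent-3-en-1-yl)-4-(triethylsilyloxy)cyclohexyl]acetaldehyde | C#CCC[C@@H]1[C@@](C)(CCC=C(C)C)[C@@H](O[Si](CC)(CC)CC)CC[C@@]1(C)CC=O
F2 | step 17 | 1-{3,5-dibromo-2-[tri(propan-2-yl)silyloxy]phenyl}-2-[(1S,2S,3R,4S)-2-(but-3-yn-1-yl)-1,3-dimethyl-3-(4-methylpent-3-en-1-yl)-4-(triethylsilyloxy)cyclohexyl]ethan-1-ol (carbinol epimers) | C#CCC[C@@H]1[C@@](C)(CCC=C(C)C)[C@@H](O[Si](CC)(CC)CC)CC[C@@]1(C)CC(O)c1cc(Br)cc(Br)c1O[Si](C(C)C)(C(C)C)C(C)C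
F3 | step 17 | triethyl{[(1S,2R,3S,4S)-3-(but-3-yn-1-yl)-4-[(E)-2-{3,5-dibromo-2-[tri(propan-2-yl)silyloxy]phenyl}ethenyl]-2,4-dimethyl-2-(4-methylpent-3-en-1-yl)cyclohexyl]oxy}silane | C#CCC[C@@H]1[C@@](C)(CCC=C(C)C)[C@@H](O[Si](CC)(CC)CC)CC[C@@]1(C)/C=C/c1cc(Br)cc(Br)c1O[Si](C(C)C)(C(C)C)C(C)C
F4 | step 4 | methyl 2-[(1S,6R)-1-methyl-2-oxo-6-[4-(trimethylsilyl)but-3-yn-1-yl]cyclohex-3-en-1-yl]acetate | C[Si](C)(C)C#CCC[C@@H]1CC=CC(=O)[C@@]1(C)CC(=O)OC
F5 | step 4 | 3,4-epoxide of F4 (epoxide configuration immaterial) | C[Si](C)(C)C#CCC[C@@H]1CC2OC2C(=O)[C@@]1(C)CC(=O)OC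
F6 | step 4 | methyl 2-[(1S,6R)-4-hydroxy-1-methyl-6-[4-(trimethylsilyl)but-3-yn-1-yl]cyclohex-2-en-1-yl]acetate (C4 epimers) | C[Si](C)(C)C#CCC[C@@H]1CC(O)C=C[C@@]1(C)CC(=O)OC
F7 | step 7 | methyl 2-[(1R,5R,6S)-1,5-dimethyl-4-oxo-5-(prop-2-en-1-yl)-6-[4-(trimethylsilyl)but-3-yn-1-yl]cyclohex-2-en-1-yl]acetate | C[Si](C)(C)C#CCC[C@@H]1[C@@](C)(CC=C)C(=O)C=C[C@@]1(C)CC(=O)OC
F8 | step 7 | methyl 2-[(1R,5R,6S)-5-(3-hydroxypropyl)-1,5-dimethyl-4-oxo-6-[4-(trimethylsilyl)but-3-yn-1-yl]cyclohex-2-en-1-yl]acetate | C[Si](C)(C)C#CCC[C@@H]1[C@@](C)(CCCO)C(=O)C=C[C@@]1(C)CC(=O)OC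
F9 | step 7 | methyl 2-[(1R,5R,6S)-1,5-dimethyl-4-oxo-5-(3-oxopropyl)-6-[4-(trimethylsilyl)but-3-yn-1-yl]cyclohex-2-en-1-yl]acetate | C[Si](C)(C)C#CCC[C@@H]1[C@@](C)(CCC=O)C(=O)C=C[C@@]1(C)CC(=O)OC
F10 | step 9 | {2,4-dibromo-6-[((1R,4aS,5R,8aS)-5,8a-dimethyl-2-methylidene-5-(4-methylpent-3-en-1-yl)-6-oxodecahydronaphthalen-1-yl)methyl]phenoxy}tri(propan-2-yl)silane | C=C1CC[C@@H]2[C@@](C)(CCC=C(C)C)C(=O)CC[C@@]2(C)[C@@H]1Cc1cc(Br)cc(Br)c1O[Si](C(C)C)(C(C)C)C(C)C
F11 | step 9 | {2,4-dibromo-6-[((1R,4aS,5R,6R,8aS)-6-hydroxy-5,8a-dimethyl-2-methylidene-5-(4-methylpent-3-en-1-yl)decahydronaphthalen-1-yl)methyl]phenoxy}tri(propan-2-yl)silane | C=C1CC[C@@H]2[C@@](C)(CCC=C(C)C)[C@H](O)CC[C@@]2(C)[C@@H]1Cc1cc(Br)cc(Br)c1O[Si](C(C)C)(C(C)C)C(C)C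
F12 | step 19 | (1R,4aS,5R,6S,8aS)-6-chloromethanesulfonate of 28 | C=C1CC[C@@H]2[C@@](C)(CCC=C(C)C)[C@@H](OS(=O)(=O)CCl)CC[C@@]2(C)[C@@H]1Cc1cc(Br)cc(Br)c1O[Si](C(C)C)(C(C)C)C(C)C
F13 | step 21 | {2,4-dibromo-6-[((1R,4aS,5R,6R,8aS)-6-bromo-5-[(3S)-4-bromo-3-hydroxy-4-methylpentyl]-5,8a-dimethyl-2-methylidenedecahydronaphthalen-1-yl)methyl]phenoxy}tri(propan-2-yl)silane | C=C1CC[C@@H]2[C@@](C)(CC[C@H](O)C(C)(C)Br)[C@H](Br)CC[C@@]2(C)[C@@H]1Cc1cc(Br)cc(Br)c1O[Si](C(C)C)(C(C)C)C(C)C
A1 | alternative 1 | 6-bromo-2-(but-3-yn-1-yl)-1,3-dimethylcyclohex-3-ene-1-carbaldehyde (configuration as in the SMILES) | C#CCC[C@@H]1[C@@](C)(C=O)[C@H](Br)CC=C1C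
A2 | alternative 1 | (E)-3-bromo-2-methylprop-2-enal | O=C/C(C)=C/Br
A3 | alternative 1 | (E)-3-methylocta-1,3-dien-7-yne | C=C/C(C)=C/CCC#C
A4 | alternative 2 | trans-decalin hydroxy ester with the C1 ketone as its ethylene ketal (configuration as in the SMILES) | C1CC[C@@H]2[C@@](C)(CC(=O)OCC)[C@H](O)CC[C@@]2(C)C13OCCO3
A5 | alternative 3 | aryl triisopropylsilyl, alkyl tert-butyldimethylsilyl bis-ether of the full carbon skeleton | C=C1CC[C@@H]2[C@@](C)(CCC=C(C)C)[C@@H](O[Si](C)(C)C(C)(C)C)CC[C@@]2(C)[C@@H]1Cc1cc(Br)cc(Br)c1O[Si](C(C)C)(C(C)C)C(C)C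
A6 | alternative 3 | 3,5-dibromo-2H-pyran-2-one | O=c1occ(Br)cc1Br
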